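## Retrosynthetic overview

1. Ester C–O: the target is cut into the 8-hydroxy α-methylene lactone core and an acetonide-protected (E)-4-hydroxy-2-(hydroxymethyl)but-2-enoic acid, made from but-2-yne-1,4-diol by syn-hydrostannation and carboxylation.
2. Cyclohexane and lactone together: the ring-fusion C–C bond, the lactone C–C(=O) bond and the lactone C–O bond are cut in one stroke to an acyclic allenyl aldehyde plus CO (intramolecular hetero-Pauson–Khand [2+2+1]).
3. Allenyl aldehyde from the acid by redox; the vicinal quaternary/tertiary pair comes from a boron-enolate Ireland–Claisen rearrangement of an (E)-allylic 3-methylbut-3-enoate.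
4. The allylic alcohol with its allenyl carbinol comes from one LiAlH4 operation (ester reduction plus SN2′ reduction of a 4-methoxy propargylic alcohol) on a catalytic asymmetric vinylogous Mukaiyama aldol adduct of 4-methoxybut-2-ynal.
5. Ring order: no ring exists until step 9; carbocycle and lactone then form in the same operation.

Assumption: the antipodes written for the two chiral controllers (bisphosphoramide in step 3, diazaborolidine in step 6) are those taken to give the (R)-carbinol and the (2R,3R)-acid; if the observed sense is opposite, the mirror-image controller is used and nothing else changes.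

## Route

Step 1
Reactants: 1 3-methoxyprop-1-yne
Product: 2 4-methoxybut-2-ynal
Conditions: n-BuLi, THF, −78 °C; DMF, −78 → 0 °C; poured into cold aq. KH2PO4/MTBE
Reagents that add atoms: N,N-dimethylformamide, CN(C)C=O
Why: Formylation of the lithium acetylide with DMF, with a phosphate reverse quench that releases the ynal without amine conjugate addition.

Step 2
Reactants: 3 methyl 3-methylbut-2-enoate
Product: 4 (1Z)-1-[(tert-butyldimethylsilyl)oxy]-1-methoxy-3-methylbuta-1,3-diene
Conditions: LDA, THF, −78 °C; TBSCl, DMPU, −78 °C → rt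
Reagents that add atoms: tert-butyldimethylsilyl chloride, CC(C)(C)[Si](C)(C)Cl
Why: Kinetic γ-deprotonation of the senecioate gives the lithium dienolate, which is O-silylated to the silyl ketene acetal (silyl dienolate formation).

Step 3
Reactants: 2 4-methoxybut-2-ynal; 4 (1Z)-1-[(tert-butyldimethylsilyl)oxy]-1-methoxy-3-methylbuta-1,3-diene
Product: 5 methyl (2E,5R)-5-hydroxy-8-methoxy-3-methyloct-2-en-6-ynoate
Conditions: SiCl4 (1.1 equiv), (R,R)-binaphthyldiamine-derived bisphosphoramide (2 mol %), CH2Cl2, −78 °C; aq. NaHCO3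
Reagents that add atoms: none
Why: Lewis-base-activated SiCl4 vinylogous Mukaiyama aldol reaction, γ-selective with an (E)-enoate from an open transition state; the chiral phosphoramide-bound silicon cation selects the aldehyde face and sets the (5R) carbinol.

Step 4
Reactants: 5 methyl (2E,5R)-5-hydroxy-8-methoxy-3-methyloct-2-en-6-ynoate
Product: 6 (2E,5R)-3-methylocta-2,6,7-triene-1,5-diol
Conditions: LiAlH4 (3 equiv), Et2O, 0 °C → reflux; H2O/aq. NaOH work-up
Reagents that add atoms: none
Why: LiAlH4 reduces the ester 1,2 and the propargylic alkoxide directs trans-hydroalumination followed by 1,2-elimination of methoxide (SN2′ reduction of a 4-alkoxy-2-alkyn-1-ol to an α-allenol); the carbinol centre is untouched.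

Step 5
Reactants: 6 (2E,5R)-3-methylocta-2,6,7-triene-1,5-diol; 7 3-methylbut-3-enoic acid
Product: 9 (2E,5R)-5-[(tert-butyldimethylsilyl)oxy]-3-methylocta-2,6,7-trien-1-yl 3-methylbut-3-enoate, via hydroxy ester 8 (not isolated)
Conditions: EDC·HCl, DMAP (cat.), CH2Cl2, −20 °C; then TBSCl, imidazole, rt
Reagents that add atoms: tert-butyldimethylsilyl chloride, CC(C)(C)[Si](C)(C)Cl
Why: Carbodiimide (Steglich-type) esterification at low temperature takes the primary allylic hydroxyl in preference to the hindered secondary allenyl carbinol, which is then silylated in the same flask.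

Step 6
Reactants: 9 (2E,5R)-5-[(tert-butyldimethylsilyl)oxy]-3-methylocta-2,6,7-trien-1-yl 3-methylbut-3-enoate
Product: 10 (2R,3R,5R)-5-[(tert-butyldimethylsilyl)oxy]-3-ethenyl-3-methyl-2-(prop-1-en-2-yl)octa-6,7-dienoic acid
Conditions: (S,S)-2-bromo-4,5-diphenyl-1,3-bis{[3,5-bis(trifluoromethyl)phenyl]sulfonyl}-1,3,2-diazaborolidine (1.2 equiv), Et3N, toluene/hexane, −78 → 4 °C; aq. work-up
Reagents that add atoms: none
Why: Boron-enolate Ireland–Claisen rearrangement in which the E(O) boron dienolate and the (E)-alkene pass through a chair with the chain equatorial and the isopropenyl group axial, giving the (2R*,3R*) quaternary/tertiary pair, while the C2-symmetric sulfonamide controller shields one enolate face to give (2R,3R) beside the spectator (5R) centre.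

Step 7
Reactants: 10 (2R,3R,5R)-5-[(tert-butyldimethylsilyl)oxy]-3-ethenyl-3-methyl-2-(prop-1-en-2-yl)octa-6,7-dienoic acid
Product: 11 (2R,3R,5R)-5-[(tert-butyldimethylsilyl)oxy]-3-ethenyl-3-methyl-2-(prop-1-en-2-yl)octa-6,7-dien-1-ol
Conditions: LiAlH4, Et2O, 0 °C; H2O/aq. NaOH work-up
Reagents that add atoms: none
Why: Hydride reduction of the carboxylic acid proceeds through the carboxylate, so the α-centre does not epimerise and the silyl ether, allene and isolated alkenes are inert.

Step 8
Reactants: 11 (2R,3R,5R)-5-[(tert-butyldimethylsilyl)oxy]-3-ethenyl-3-methyl-2-(prop-1-en-2-yl)octa-6,7-dien-1-ol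
Product: 12 (2R,3R,5R)-5-[(tert-butyldimethylsilyl)oxy]-3-ethenyl-3-methyl-2-(prop-1-en-2-yl)octa-6,7-dienal
Conditions: Dess–Martin periodinane, CH2Cl2, 0 °C; used at once, kept below 25 °C
Reagents that add atoms: none
Why: Dess–Martin oxidation is base-free, so the β,γ-unsaturated α-stereocentre neither epimerises nor moves into conjugation.

Step 9
Reactants: 12 (2R,3R,5R)-5-[(tert-butyldimethylsilyl)oxy]-3-ethenyl-3-methyl-2-(prop-1-en-2-yl)octa-6,7-dienal
Product: 13 (3aR,4R,6R,7R,7aS)-4-[(tert-butyldimethylsilyl)oxy]-6-ethenyl-6-methyl-3-methylidene-7-(prop-1-en-2-yl)hexahydro-1-benzofuran-2(3H)-one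
Conditions: Mo(CO)3(DMF)3 (1.5 equiv), CO (1 atm), THF, 23 °C
Reagents that add atoms: carbon monoxide, [C-]#[O+]
Why: Proposed new method: Mo(0) binds the aldehyde and the proximal allene π-bond, oxidative cyclisation forms the cyclohexane C–C bond as an oxamolybdacycle, and CO insertion with C–O reductive elimination closes the α-methylene lactone, so both rings and the lactone carbonyl arrive in one hetero-Pauson–Khand [2+2+1] operation; a chair-like cyclisation with isopropenyl, vinyl, silyloxy, the new C–O and the allenyl carbon all equatorial (an axial C–O would meet the axial methyl 1,3) is expected to set the two ring-fusion centres trans; the closest known reactions are the Mo(CO)6/DMSO- and Ru3(CO)12-mediated cyclocarbonylations of allenyl aldehydes at 100–120 °C (cis-fused in less substituted cases) and the room-temperature Mo(CO)3(DMF)3 hetero-Pauson–Khand reaction of ynals.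

Step 10
Reactants: 13 (3aR,4R,6R,7R,7aS)-4-[(tert-butyldimethylsilyl)oxy]-6-ethenyl-6-methyl-3-methylidene-7-(prop-1-en-2-yl)hexahydro-1-benzofuran-2(3H)-one
Product: 14 (3aS,4R,6R,7R,7aS)-6-ethenyl-4-hydroxy-6-methyl-3-methylidene-7-(prop-1-en-2-yl)hexahydro-1-benzofuran-2(3H)-one
Conditions: HF·pyridine, pyridine/THF, 0 °C → rt
Reagents that add atoms: none
Why: Buffered fluoride desilylation frees the secondary alcohol without conjugate addition to the α-methylene lactone (the descriptor at C3a changes only through CIP priorities).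

Step 11
Reactants: 15 but-2-yne-1,4-diol
Product: 16 (2E)-2-(tributylstannyl)but-2-ene-1,4-diol
Conditions: Bu3SnH, PdCl2(PPh3)2 (1 mol %), THF, rt
Reagents that add atoms: tributyltin hydride, CCCC[SnH](CCCC)CCCC
Why: Palladium-catalysed hydrostannation adds H and Sn syn across the symmetrical alkyne, which fixes the two CH2OH groups cis.

Step 12
Reactants: 16 (2E)-2-(tributylstannyl)but-2-ene-1,4-diol
Product: 17 tributyl(2,2-dimethyl-4,7-dihydro-1,3-dioxepin-5-yl)stannane
Conditions: 2,2-dimethoxypropane, PPTS (cat.), CH2Cl2, rt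
Reagents that add atoms: 2,2-dimethoxypropane, COC(C)(C)OC
Why: Transacetalisation closes the seven-membered acetonide on the cis-diol and locks the alkene geometry in a ring.

Step 13
Reactants: 17 tributyl(2,2-dimethyl-4,7-dihydro-1,3-dioxepin-5-yl)stannane
Product: 18 2,2-dimethyl-4,7-dihydro-1,3-dioxepine-5-carboxylic acid
Conditions: n-BuLi, THF, −78 °C; CO2 (g), −78 °C; aq. NaH2PO4; used directly
Reagents that add atoms: carbon dioxide, O=C=O
Why: Tin–lithium exchange gives the vinyllithium with retention, and carboxylation at −78 °C outruns β-alkoxide elimination.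

Step 14
Reactants: 14 (3aS,4R,6R,7R,7aS)-6-ethenyl-4-hydroxy-6-methyl-3-methylidene-7-(prop-1-en-2-yl)hexahydro-1-benzofuran-2(3H)-one; 18 2,2-dimethyl-4,7-dihydro-1,3-dioxepine-5-carboxylic acid
Product: 19 (3aS,4R,6R,7R,7aS)-6-ethenyl-6-methyl-3-methylidene-2-oxo-7-(prop-1-en-2-yl)octahydro-1-benzofuran-4-yl 2,2-dimethyl-4,7-dihydro-1,3-dioxepine-5-carboxylate
Conditions: 18, 2,4,6-trichlorobenzoyl chloride, Et3N, THF, rt; then 14, DMAP, toluene, rt
Reagents that add atoms: none
Why: Yamaguchi esterification acylates the hindered equatorial secondary alcohol with retention, and the ring-locked enoate cannot isomerise.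

Step 15
Reactants: 19 (3aS,4R,6R,7R,7aS)-6-ethenyl-6-methyl-3-methylidene-2-oxo-7-(prop-1-en-2-yl)octahydro-1-benzofuran-4-yl 2,2-dimethyl-4,7-dihydro-1,3-dioxepine-5-carboxylate
Product: 20 (3aS,4R,6R,7R,7aS)-6-ethenyl-6-methyl-3-methylidene-2-oxo-7-(prop-1-en-2-yl)octahydro-1-benzofuran-4-yl (2E)-4-hydroxy-2-(hydroxymethyl)but-2-enoate
Conditions: AcOH/THF/H2O (3:1:1), rt
Reagents that add atoms: none
Why: Mild acid hydrolysis of the strained seven-membered acetonide releases the two primary alcohols; the cis ring geometry becomes the (E)-enoate and the lactone and ester are untouched.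

## Compound list

1 | 3-methoxyprop-1-yne | COCC#C | starting material
2 | 4-methoxybut-2-ynal | COCC#CC=O | intermediate
3 | methyl 3-methylbut-2-enoate | COC(=O)C=C(C)C | starting material
4 | (1Z)-1-[(tert-butyldimethylsilyl)oxy]-1-methoxy-3-methylbuta-1,3-diene | C=C(C)/C=C(\O[Si](C)(C)C(C)(C)C)OC | intermediate
5 | methyl (2E,5R)-5-hydroxy-8-methoxy-3-methyloct-2-en-6-ynoate | COC(=O)/C=C(\C)C[C@@H](O)C#CCOC | intermediate
6 | (2E,5R)-3-methylocta-2,6,7-triene-1,5-diol | OC/C=C(\C)C[C@@H](O)C=C=C | intermediate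
7 | 3-methylbut-3-enoic acid | C=C(C)CC(=O)O | starting material
8 | (2E,5R)-5-hydroxy-3-methylocta-2,6,7-trien-1-yl 3-methylbut-3-enoate | C=C(C)CC(=O)OC/C=C(\C)C[C@@H](O)C=C=C | intermediate
9 | (2E,5R)-5-[(tert-butyldimethylsilyl)oxy]-3-methylocta-2,6,7-trien-1-yl 3-methylbut-3-enoate | C=C(C)CC(=O)OC/C=C(\C)C[C@@H](O[Si](C)(C)C(C)(C)C)C=C=C | intermediate
10 | (2R,3R,5R)-5-[(tert-butyldimethylsilyl)oxy]-3-ethenyl-3-methyl-2-(prop-1-en-2-yl)octa-6,7-dienoic acid | OC(=O)[C@H](C(C)=C)[C@@](C)(C=C)C[C@@H](O[Si](C)(C)C(C)(C)C)C=C=C | intermediate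
11 | (2R,3R,5R)-5-[(tert-butyldimethylsilyl)oxy]-3-ethenyl-3-methyl-2-(prop-1-en-2-yl)octa-6,7-dien-1-ol | OC[C@H](C(C)=C)[C@@](C)(C=C)C[C@@H](O[Si](C)(C)C(C)(C)C)C=C=C | intermediate
12 | (2R,3R,5R)-5-[(tert-butyldimethylsilyl)oxy]-3-ethenyl-3-methyl-2-(prop-1-en-2-yl)octa-6,7-dienal | O=C[C@H](C(C)=C)[C@@](C)(C=C)C[C@@H](O[Si](C)(C)C(C)(C)C)C=C=C | intermediate
13 | (3aR,4R,6R,7R,7aS)-4-[(tert-butyldimethylsilyl)oxy]-6-ethenyl-6-methyl-3-methylidene-7-(prop-1-en-2-yl)hexahydro-1-benzofuran-2(3H)-one | C=C[C@@]1(C)C[C@@H](O[Si](C)(C)C(C)(C)C)[C@@H]2C(=C)C(=O)O[C@H]2[C@@H]1C(=C)C | intermediate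
14 | (3aS,4R,6R,7R,7aS)-6-ethenyl-4-hydroxy-6-methyl-3-methylidene-7-(prop-1-en-2-yl)hexahydro-1-benzofuran-2(3H)-one | C=C[C@@]1(C)C[C@@H](O)[C@@H]2C(=C)C(=O)O[C@H]2[C@@H]1C(=C)C | intermediate
15 | but-2-yne-1,4-diol | OCC#CCO | starting material
16 | (2E)-2-(tributylstannyl)but-2-ene-1,4-diol | OC/C=C(\CO)[Sn](CCCC)(CCCC)CCCC | intermediate
17 | tributyl(2,2-dimethyl-4,7-dihydro-1,3-dioxepin-5-yl)stannane | CC1(C)OCC=C(CO1)[Sn](CCCC)(CCCC)CCCC | intermediate
18 | 2,2-dimethyl-4,7-dihydro-1,3-dioxepine-5-carboxylic acid | CC1(C)OCC=C(CO1)C(=O)O | intermediate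
19 | (3aS,4R,6R,7R,7aS)-6-ethenyl-6-methyl-3-methylidene-2-oxo-7-(prop-1-en-2-yl)octahydro-1-benzofuran-4-yl 2,2-dimethyl-4,7-dihydro-1,3-dioxepine-5-carboxylate | C=C[C@@]1(C)C[C@@H](OC(=O)C3=CCOC(C)(C)OC3)[C@@H]2C(=C)C(=O)O[C@H]2[C@@H]1C(=C)C | intermediate
20 | (3aS,4R,6R,7R,7aS)-6-ethenyl-6-methyl-3-methylidene-2-oxo-7-(prop-1-en-2-yl)octahydro-1-benzofuran-4-yl (2E)-4-hydroxy-2-(hydroxymethyl)but-2-enoate | C=C[C@@]1(C)C[C@@H](OC(=O)/C(=C/CO)CO)[C@@H]2C(=C)C(=O)O[C@H]2[C@@H]1C(=C)C | target

## Step count and risks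

Total step count: 15.
Longest linear sequence: 11 steps (1, 3, 4, 5, 6, 7, 8, 9, 10, 14, 15).

Steps most likely to fail:

Step 9 (double ring closure). The risks are a cis ring fusion as in the simpler precedents, a Mo-mediated reaction that is too slow at room temperature, and loss of 12 on warming by [3,3] shift of its 3-formyl-1,5-diene or by isomerisation to the conjugated enal. The fallback sets out from 12 and forms the rings one at a time. A bromo-Prins allene–aldehyde cyclisation (TiBr4, CH2Cl2, −78 °C) runs through a chair with all substituents but the methyl equatorial; the vinyl cation is captured by bromide to give (1S,2R,3R,5R,6R)-2-(1-bromoethenyl)-3-[(tert-butyldimethylsilyl)oxy]-5-ethenyl-5-methyl-6-(prop-1-en-2-yl)cyclohexan-1-ol F1. Palladium-catalysed carbonylative lactonisation of F1 (Pd(PPh3)4, CO 1 atm, Et3N, THF, 60 °C) then closes the α-methylene lactone and the route is rejoined at 13.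

Step 6 (Ireland–Claisen). The risks are an unfavourable boron dienolate geometry for the β,γ-unsaturated ester, a slow rearrangement onto the fully substituted alkene carbon, and an uncertain facial sense. The fallback sets out from 8 (step 5 stopped before silylation) and uses the carbinol centre to sort the diastereomers instead of a chiral reagent. An LDA/TMSCl Ireland–Claisen rearrangement (THF, −78 °C → rt, excess reagents to mask the hydroxyl in situ) with acidic work-up gives directly two δ-lactones, separable on silica: (3R,4R,6R)-4-ethenyl-4-methyl-6-(propa-1,2-dien-1-yl)-3-(prop-1-en-2-yl)oxan-2-one F2 and its (3S,4S,6R)-diastereomer F3. F2 is opened with MeNH(OMe)·HCl/Me3Al to (2R,3R,5R)-3-ethenyl-5-hydroxy-N-methoxy-N,3-dimethyl-2-(prop-1-en-2-yl)octa-6,7-dienamide F4. Silylation (TBSOTf, 2,6-lutidine) gives (2R,3R,5R)-5-[(tert-butyldimethylsilyl)oxy]-3-ethenyl-N-methoxy-N,3-dimethyl-2-(prop-1-en-2-yl)octa-6,7-dienamide F5, and DIBAL-H at −78 °C reduces F5 to the aldehyde, rejoining the route at 12.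

Step 3 (asymmetric vinylogous aldol). The risks are modest enantioselectivity with a small ynal, α-attack, and some (Z)-enoate. The fallback sets out from 2 and 4 and sets the carbinol by reduction instead of C–C bond formation. A BF3·OEt2-mediated vinylogous Mukaiyama aldol gives racemic methyl (2E)-5-hydroxy-8-methoxy-3-methyloct-2-en-6-ynoate F6. Dess–Martin oxidation gives methyl (2E)-8-methoxy-3-methyl-5-oxooct-2-en-6-ynoate F7, which is reduced at once by Noyori transfer hydrogenation (RuCl[(R,R)-TsDPEN](p-cymene), HCO2H/Et3N, rt). The (R,R)-catalyst gives the (R)-propargylic alcohol, and the route is rejoined at 5.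

Further compounds
F1 | step 9 | (1S,2R,3R,5R,6R)-2-(1-bromoethenyl)-3-[(tert-butyldimethylsilyl)oxy]-5-ethenyl-5-methyl-6-(prop-1-en-2-yl)cyclohexan-1-ol | C=C[C@@]1(C)C[C@@H](O[Si](C)(C)C(C)(C)C)[C@H](C(Br)=C)[C@@H](O)[C@@H]1C(=C)C
F2 | step 6 | (3R,4R,6R)-4-ethenyl-4-methyl-6-(propa-1,2-dien-1-yl)-3-(prop-1-en-2-yl)oxan-2-one | O=C1[C@H](C(C)=C)[C@@](C)(C=C)C[C@H](C=C=C)O1
F3 | step 6 | (3S,4S,6R)-4-ethenyl-4-methyl-6-(propa-1,2-dien-1-yl)-3-(prop-1-en-2-yl)oxan-2-one | O=C1[C@@H](C(C)=C)[C@](C)(C=C)C[C@H](C=C=C)O1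
F4 | step 6 | (2R,3R,5R)-3-ethenyl-5-hydroxy-N-methoxy-N,3-dimethyl-2-(prop-1-en-2-yl)octa-6,7-dienamide | CON(C)C(=O)[C@H](C(C)=C)[C@@](C)(C=C)C[C@@H](O)C=C=C
F5 | step 6 | (2R,3R,5R)-5-[(tert-butyldimethylsilyl)oxy]-3-ethenyl-N-methoxy-N,3-dimethyl-2-(prop-1-en-2-yl)octa-6,7-dienamide | CON(C)C(=O)[C@H](C(C)=C)[C@@](C)(C=C)C[C@@H](O[Si](C)(C)C(C)(C)C)C=C=C
F6 | step 3 | methyl (2E)-5-hydroxy-8-methoxy-3-methyloct-2-en-6-ynoate (racemate) | COC(=O)/C=C(\C)CC(O)C#CCOC
F7 | step 3 | methyl (2E)-8-methoxy-3-methyl-5-oxooct-2-en-6-ynoate | COC(=O)/C=C(\C)CC(=O)C#CCOC
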